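The numbers in the tables come from a simulation with made-up constants, noise included.

I started from a leftover: the charge of Z minus c(X) at the time asked of amber.

common to all: Z 0.100 M
- violet: J 0.100 M
- grey: J 0.200 M
- amber: J 0.460 M; time 38 h

- violet run (time / h: [X] / M): 6.3: 0.0151; 13: 0.0265; 19: 0.0331; 25: 0.0369; 32: 0.0401; 38: 0.0432
- grey run (time / h: [X] / M): 6.3: 0.0260; 13: 0.0412; 19: 0.0492; 25: 0.0537; 32: 0.0573; 38: 0.0595

(standard deviation of a reading: 3 × 10⁻⁴ M)

* order of the initial rate in [J], near the charge of the violet run, the rate being that where two percent of its Z are X
* X in the amber run at 38 h, as a share of the Z charged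

- Overall: Z + J -> X.
- Constant volume, constant temperature.
- "The second partner" is J.
- An order is taken over about fifteen percent of the charge, up and down.

Two times carried my reckoning. One was the asked 38 h. The other was the fold time, the time in which the leftover falls by a factor e, on average over that span. The violet run gave 67.2 h, and the grey run gave 42.0 h. Asked time over fold time counts the turnovers, and the leftover share is e to the minus that count.

An opening time would not serve. The first grey reading gave 20.9 h, and the whole grey span gave twice that, so the grey run slowed. The span average carries that slowing.

From violet to grey, the fold time shrank as c(J) to the power 0.676, a reading from two runs. I carried that power to amber. That gave a fold time of 23.9 h, 1.59 turnovers and a share of 79.6%.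

The forecast gave an order of 0.87 (0.65 to 1.05) and a share of 71% (57% to 84%), holding that “something is being lost or opposing the reaction”.

The flask gave an order of 0.69 and a share of 77.7%, so my share stood 1.9 percentage points higher.

    Z ⇌ L + G (0.4680 h⁻¹, 0.9792 M⁻¹ h⁻¹)
    L + J → X (0.5040 M⁻¹ h⁻¹)
    2 J → Ky (0.4896 M⁻¹ h⁻¹)
    Z + J + X → 2 X (44.28 M⁻² h⁻¹)

The amber share means a fold time of 25.3 h, or 1.50 turnovers. One reason amber got that far is the conversion of Z + J + X into 2 X. The amber run without that conversion ended at 57.4%, which means a fold time of 44.6 h and 0.852 turnovers.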